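The strategy rests on a bond that the target does not contain. Joining the ketone carbon (C2 of the hexadecanone chain) to C1 of the butyl group turns the target into an isomer, a 2-propyl-3-tetradecyl-8-oxabicyclo[3.2.1]octan-3-ol. Its bridgeheads are oxolane C2 and C5, so they can only be cis. The key step cuts this bond again. A redox-neutral alkoxyl-radical β-scission opens the seven-membered carbocycle and releases the ketone, the butyl chain and the cis-oxolane in one operation. It also erases both auxiliary stereocentres, so all epimers converge. The precursor arises in three steps from commercial meso 8-oxabicyclo[3.2.1]octan-3-one. The absolute configuration is fixed by which enantiotopic α-CH2 is allylated.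

Key step: step 4

Assumption: the sense of the chiral-amide deprotonation of 1 is assigned by analogy with 4-substituted cyclohexanones. If the bicyclic ketone responds in the opposite sense, the equally commercial (R,R)-amine hydrochloride is used and nothing else changes.
Remark: 4, 5 and 7 are drawn as the expected major C2/C3 epimers. Minor epimers are carried along, because both centres vanish in step 4.

Step 1
Reactants: 1 8-oxabicyclo[3.2.1]octan-3-one (meso); 2 allyl bromide
Product: 4 (1S,2S,5R)-2-(prop-2-en-1-yl)-8-oxabicyclo[3.2.1]octan-3-one (allyl exo), via lithium enolate 3 (not isolated)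
Conditions: bis[(S)-1-phenylethyl]amine·HCl, n-BuLi (2 equiv), THF, −78 → 0 °C; 1, −100 °C; then 2, DMPU, −78 → −40 °C
Reagents that add atoms: allyl bromide (2), C=CCBr
Why: Enantioselective deprotonation of a meso ketone by a C2-symmetric chiral lithium amide–LiCl aggregate should remove one of the two enantiotopic exo (axial) α-hydrogens, and SN2 allylation of enolate 3 on its open exo face sets C2 as drawn, the choice of α-carbon (not the C2 configuration) being what fixes the absolute sense of bridgeheads C1 and C5 for the rest of the route.

Step 2
Reactants: 4 (1S,2S,5R)-2-(prop-2-en-1-yl)-8-oxabicyclo[3.2.1]octan-3-one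
Product: 5 (1S,2S,5R)-2-propyl-8-oxabicyclo[3.2.1]octan-3-one
Conditions: H2 (1 atm), Pd/C, EtOAc, rt
Reagents that add atoms: none
Why: Heterogeneous catalytic hydrogenation saturates the terminal alkene under neutral conditions that leave the ketone, the ether bridge and all stereocentres untouched, and it removes the alkene that would otherwise trap the alkoxyl radical of step 4.

Step 3
Reactants: 5 (1S,2S,5R)-2-propyl-8-oxabicyclo[3.2.1]octan-3-one; 6 tetradecylmagnesium chloride
Product: 7 (1S,2S,3S,5R)-2-propyl-3-tetradecyl-8-oxabicyclo[3.2.1]octan-3-ol (OH endo)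
Conditions: 6 (1 M in THF), LaCl3·2LiCl, THF, 0 °C → rt; aq NH4Cl
Reagents that add atoms: tetradecylmagnesium chloride (6), CCCCCCCCCCCCCC[Mg]Cl
Why: In this lanthanide-promoted Grignard 1,2-addition the oxophilic La(III) salt activates the carbonyl group and tempers the basicity so that addition should outrun enolisation and β-hydride reduction, with attack expected from the exo (equatorial) side away from the C6–C7 bridge to give the endo alcohol, although the C3 configuration is of no consequence.

Step 4
Reactants: 7 (1S,2S,3S,5R)-2-propyl-3-tetradecyl-8-oxabicyclo[3.2.1]octan-3-ol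
Product: 10 1-[(2R,5R)-5-butyloxolan-2-yl]hexadecan-2-one (target), via alkoxyl radical 8 (not isolated), via ring-opened alkyl radical 9 (not isolated)
Conditions: [Ir(dF(CF3)ppy)2(5,5'-d(CF3)bpy)]PF6 (cat.), n-Bu4P+ (MeO)2PO2− (cat.), 2,4,6-triisopropylbenzenethiol (cat.), PhMe, blue LEDs, rt
Reagents that add atoms: none
Why: The excited Ir(III) complex and the hydrogen-bonded phosphate remove an electron and the proton from the O–H of 7 in a concerted PCET to give alkoxyl radical 8, which undergoes β-scission of the C2–C3 bond to the ketone-bearing secondary radical 9; hydrogen-atom transfer from the thiol gives 10, and reduction of the thiyl radical by Ir(II) followed by protonation closes both cycles, so the step is a net isomerisation. The closest known reaction type is the light-driven PCET ring-opening isomerisation of unstrained cyclic aliphatic alcohols to linear ketones (alkoxyl-radical β-scission). No ring is closed: the seven-membered carbocycle (C1–C7) is opened at C2–C3 and the oxolane (O8, C1, C7, C6, C5) is left untouched. No stereocentre is created: bridgeheads C1 and C5 are spectators that become oxolane C5 and C2 with the cis relation imposed by the bicycle, whereas C2 and C3 become CH2 and C=O, so every C2/C3 epimer of 7 funnels into the same 10. The selectivity needed is cleavage of C3–C2 rather than C3–C4 or the bond from C3 to the tetradecyl chain, and the propyl branch secures it because only this cleavage gives a secondary radical (the other two give primary radicals) while also releasing the strain of the bicycle. Competing 1,5-hydrogen shifts from the chains are harmless because the thiol returns the hydrogen and regenerates 7, and the near-neutral medium avoids retro-oxa-Michael epimerisation of the β-alkoxy ketone.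

Compound list
1 | 8-oxabicyclo[3.2.1]octan-3-one (meso, 1R,5S) | O=C1C[C@H]2CC[C@H](O2)C1 | starting material
2 | allyl bromide | C=CCBr | starting material
3 | lithium (1S,5R)-8-oxabicyclo[3.2.1]oct-2-en-3-olate | [Li]OC1=C[C@@H]2CC[C@H](C1)O2 | intermediate
4 | (1S,2S,5R)-2-(prop-2-en-1-yl)-8-oxabicyclo[3.2.1]octan-3-one (allyl exo) | O=C1C[C@H]2CC[C@H](O2)[C@@H]1CC=C | intermediate
5 | (1S,2S,5R)-2-propyl-8-oxabicyclo[3.2.1]octan-3-one (propyl exo) | O=C1C[C@H]2CC[C@H](O2)[C@@H]1CCC | intermediate
6 | tetradecylmagnesium chloride | CCCCCCCCCCCCCC[Mg]Cl | starting material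
7 | (1S,2S,3S,5R)-2-propyl-3-tetradecyl-8-oxabicyclo[3.2.1]octan-3-ol (OH endo, tetradecyl exo) | CCCCCCCCCCCCCC[C@]1(O)C[C@H]2CC[C@H](O2)[C@@H]1CCC | intermediate
8 | alkoxyl radical derived from 7 by loss of the O–H hydrogen | CCCCCCCCCCCCCC[C@]1([O])C[C@H]2CC[C@H](O2)[C@@H]1CCC | intermediate
9 | 1-[(2R,5R)-5-(2-oxohexadecyl)oxolan-2-yl]butyl radical | CCCCCCCCCCCCCCC(=O)C[C@H]1CC[C@H](O1)[CH]CCC | intermediate
10 | 1-[(2R,5R)-5-butyloxolan-2-yl]hexadecan-2-one (cis) | CCCCCCCCCCCCCCC(=O)C[C@H]1CC[C@@H](CCCC)O1 | target

Total step count: 4
Longest linear sequence: 4 steps (1 → 4 → 5 → 7 → 10)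

Steps most likely to fail

**Step 4.**
- What may go wrong: O–H activation of the crowded tertiary carbinol may be slow. Hydrogen shuttling may consume the alkoxyl radical unproductively. Cleavage may also occur towards a primary radical on the unbranched side or in the chain.
- Fallback: the same C2–C3 bond is cut by a polar oxidative route instead of a radical one, setting out from 5.
- Baeyer–Villiger oxidation (mCPBA, NaHCO3, CH2Cl2), in which the more substituted C2 migrates with retention, should give the lactone (1S,2S,6R)-2-propyl-3,9-dioxabicyclo[4.2.1]nonan-4-one F1.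
- Ring opening with MeNH(OMe)·HCl and i-PrMgCl should give the hydroxy Weinreb amide 2-{(2R,5S)-5-[(1S)-1-hydroxybutyl]oxolan-2-yl}-N-methoxy-N-methylacetamide F2.
- 1,1'-Thiocarbonyldiimidazole converts the alcohol into the O-imidazolylthiocarbonyl derivative F3.
- Barton–McCombie deoxygenation (Bu3SnH, AIBN, PhMe, 90 °C) should give 2-[(2R,5R)-5-butyloxolan-2-yl]-N-methoxy-N-methylacetamide F4.
- Addition of 6 (Weinreb ketone synthesis) comes back to the route at 10.

**Step 1.**
- What may go wrong: enantiomeric purity may erode through proton exchange among enolate 3, ketone 1 and the amine during the comparatively slow C-allylation. Double allylation may occur. The oxygen bridge may be lost by β-elimination if the enolate is warmed.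
- Fallback: the deprotonation is separated from the C–C bond formation, setting out from 1.
- The same chiral amide is used with Me3SiCl already present (internal quench, THF, −100 °C), which should give the isolable enol silane [(1S,5R)-8-oxabicyclo[3.2.1]oct-2-en-3-yl]oxy(trimethyl)silane F5.
- The allyl group is then delivered regiospecifically through a π-allylpalladium complex (Tsuji–Trost allylation with allyl methyl carbonate, Pd2(dba)3, dppe, THF) instead of by SN2 alkylation of a free lithium enolate. This comes back to the route at 4.

**Step 3.**
- What may go wrong: enolisation or β-hydride reduction of the hindered, α-branched ketone by the long-chain Grignard reagent may compete with addition.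
- Fallback: a slim sp-nucleophile without β-hydrogens is used, setting out from 5.
- Lithium tetradec-1-yn-1-ide (from 1-tetradecyne and n-BuLi, THF, −78 °C) should give the propargylic alcohol (1S,2S,3S,5R)-2-propyl-3-(tetradec-1-yn-1-yl)-8-oxabicyclo[3.2.1]octan-3-ol F6.
- Exhaustive hydrogenation (H2, Pd/C, EtOAc) comes back to the route at 7.

Further compounds
F1 | step 4 | (1S,2S,6R)-2-propyl-3,9-dioxabicyclo[4.2.1]nonan-4-one | O=C1C[C@H]2CC[C@H](O2)[C@H](CCC)O1
F2 | step 4 | 2-{(2R,5S)-5-[(1S)-1-hydroxybutyl]oxolan-2-yl}-N-methoxy-N-methylacetamide | CON(C)C(=O)C[C@H]1CC[C@H](O1)[C@@H](O)CCC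
F3 | step 4 | O-imidazolylthiocarbonyl derivative of F2 | CON(C)C(=O)C[C@H]1CC[C@H](O1)[C@@H](OC(=S)n1ccnc1)CCC
F4 | step 4 | 2-[(2R,5R)-5-butyloxolan-2-yl]-N-methoxy-N-methylacetamide | CON(C)C(=O)C[C@H]1CC[C@@H](CCCC)O1
F5 | step 1 | [(1S,5R)-8-oxabicyclo[3.2.1]oct-2-en-3-yl]oxy(trimethyl)silane | C[Si](C)(C)OC1=C[C@@H]2CC[C@H](C1)O2
F6 | step 3 | (1S,2S,3S,5R)-2-propyl-3-(tetradec-1-yn-1-yl)-8-oxabicyclo[3.2.1]octan-3-ol | CCCCCCCCCCCCC#C[C@]1(O)C[C@H]2CC[C@H](O2)[C@@H]1CCC
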